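**Retrosynthetic overview**
1. Lespeflorin B2 ⇒ (2S)-7,4'-dihydroxy-6,8-diprenylflavanone by C3–H hydroxylation trans to the aryl group (flavanone 3-hydroxylase logic); C3 is set last.
2. Flavanone ⇒ unprotected 2'-hydroxychalcone by enantioselective 6-endo-trig oxa-Michael closure (chalcone isomerase logic); this closes the C ring and sets C2.
3. Chalcone ⇒ 2,4-dihydroxy-3,5-diprenylacetophenone + 4-hydroxybenzaldehyde (Claisen–Schmidt).
4. Diprenylacetophenone ⇒ 2,4-dihydroxyacetophenone + two prenyl bromide (double C-prenylation).
5. Ring order: A and B rings are bought, the pyranone C ring is the only ring formed (step 3); no protecting group is ever isolated.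

Prenyl = 3-methylbut-2-enyl; flavonoid numbering is used throughout. The target is (2R,3R), i.e. 2,3-trans.

Assumption: the quinidine-series thiourea catalyst is taken to give the (2S)-flavanone. If the first run shows the opposite sense (a 2S-flavanone has a positive CD band near 330 nm and a negative one near 290 nm), the quinine-series pseudoenantiomer is used and nothing else changes.

**Step 1**
Reactants: 1 2,4-dihydroxyacetophenone; 2 prenyl bromide
Product: 5 2,4-dihydroxy-3,5-diprenylacetophenone, via 3-prenyl-2,4-dihydroxyacetophenone 3 (not isolated), via 5-prenyl-2,4-dihydroxyacetophenone 4 (not isolated)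
Conditions: prenyl bromide (2.3 equiv), 10% aq KOH (2.2 equiv), 0 °C → rt, 16 h, Ar; chromatography
Reagents that add atoms: prenyl bromide (compound 2), CC(C)=CCBr
Why: Direct aqueous-base C-prenylation of a phenol: in water the ambident 4-phenoxide is hydrogen-bonded at oxygen and attacks through carbon, which is only possible at C3 and C5 (ortho to the 4-oxide), so the mono-prenyl compounds 3 and 4 converge on 5; the yield is modest, O-prenyl ethers are separated, and no stereocentre is formed.

**Step 2**
Reactants: 5 2,4-dihydroxy-3,5-diprenylacetophenone; 6 4-hydroxybenzaldehyde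
Product: 8 (E)-2',4',4-trihydroxy-3',5'-diprenylchalcone, via aldol adduct 7 (not isolated)
Conditions: 50% aq KOH (excess), EtOH, 0 °C → rt, 48–72 h, Ar; then cold 1 M HCl to pH 5
Reagents that add atoms: none
Why: Claisen–Schmidt aldol condensation: the ketone enolate adds to the aldehyde and adduct 7 loses water by E1cB to the thermodynamic (E)-enone, while excess hydroxide keeps the 2'-oxygen as a delocalised phenoxide so the chalcone stays open until the cold quench; no stereocentre is formed.

**Step 3**
Reactants: 8 (E)-2',4',4-trihydroxy-3',5'-diprenylchalcone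
Product: 9 (2S)-7,4'-dihydroxy-6,8-diprenylflavanone
Conditions: N-[3,5-bis(trifluoromethyl)phenyl]-N'-(9-deoxy-epi-quinidin-9-yl)thiourea (20 mol %), PhMe–CHCl3 9:1, 4 Å MS, 25 °C, 3–5 d; recrystallise to raise ee
Reagents that add atoms: none
Why: Proposed new method: the quinuclidine nitrogen acts as general base on the chelated 2'-OH while the thiourea N–H bonds bind the enone carbonyl, so the phenoxide adds 6-endo-trig to one enone face inside a chiral ion pair and sets C2 as S; the 6'-deoxychalcone/flavanone equilibrium lies well on the flavanone side and the electron-rich flavanone reverts slowly, so the kinetic ee should be kept; the closest known reaction type is the cinchona-thiourea-catalysed asymmetric intramolecular oxa-Michael cyclisation of 2'-hydroxychalcones and of their α-alkoxycarbonyl-activated analogues to flavanones, here extended to an unactivated, electron-rich chalcone with two free spectator phenols, which will slow the reaction and may cost ee.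

**Step 4**
Reactants: 9 (2S)-7,4'-dihydroxy-6,8-diprenylflavanone
Product: 12 Lespeflorin B2 = (2R,3R)-3,7,4'-trihydroxy-6,8-diprenylflavanone, via tris-TMS enol ether 10 (not isolated), via silyloxy epoxide 11 (not isolated)
Conditions: TMSCl (6 equiv), LiHMDS (3.6 equiv), THF, –78 → –40 °C; DMDO (1.1 equiv, acetone), –78 °C, 15 min; citric acid, MeOH–H2O, 0 °C → rt
Reagents that add atoms: DMDO, CC1(C)OO1 (supplies the C3 oxygen); TMSCl, C[Si](C)(C)Cl (its silicon is present only in 10 and 11 and is lost again on work-up)
Why: Rubottom-type oxidation: in-situ-quench silylation masks both phenols and traps the C3 enolate as enol ether 10 before it can ring-open (C2 is kept), DMDO at –78 °C oxidises the much more nucleophilic enol ether in preference to the prenyl alkenes and on the face opposite the C2 aryl group, and mild acid opens epoxide 11 and removes all TMS groups to give the 2,3-trans (diequatorial, also thermodynamically preferred) ketol, i.e. 3R; the C2 descriptor changes from S to R only because C3 now outranks the aryl carbon.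

**Compound list**
1 | 2,4-dihydroxyacetophenone | CC(=O)c1ccc(O)cc1O | starting material
2 | prenyl bromide (1-bromo-3-methylbut-2-ene) | CC(C)=CCBr | starting material
3 | 2,4-dihydroxy-3-prenylacetophenone | CC(=O)c1ccc(O)c(CC=C(C)C)c1O | intermediate
4 | 2,4-dihydroxy-5-prenylacetophenone | CC(=O)c1cc(CC=C(C)C)c(O)cc1O | intermediate
5 | 2,4-dihydroxy-3,5-diprenylacetophenone | CC(=O)c1cc(CC=C(C)C)c(O)c(CC=C(C)C)c1O | intermediate
6 | 4-hydroxybenzaldehyde | O=Cc1ccc(O)cc1 | starting material
7 | aldol adduct, 1-(2,4-dihydroxy-3,5-diprenylphenyl)-3-hydroxy-3-(4-hydroxyphenyl)propan-1-one (racemic) | CC(C)=CCc1cc(C(=O)CC(O)c2ccc(O)cc2)c(O)c(CC=C(C)C)c1O | intermediate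
8 | (E)-2',4',4-trihydroxy-3',5'-diprenylchalcone | CC(C)=CCc1cc(C(=O)/C=C/c2ccc(O)cc2)c(O)c(CC=C(C)C)c1O | intermediate
9 | (2S)-7,4'-dihydroxy-6,8-diprenylflavanone | CC(C)=CCc1cc2c(c(CC=C(C)C)c1O)O[C@H](c1ccc(O)cc1)CC2=O | intermediate
10 | (2S)-4,7,4'-tris(trimethylsilyloxy)-6,8-diprenylflav-3-ene (TMS enol ether with both phenols as TMS ethers) | CC(C)=CCc1cc2c(c(CC=C(C)C)c1O[Si](C)(C)C)O[C@H](c1ccc(O[Si](C)(C)C)cc1)C=C2O[Si](C)(C)C | intermediate
11 | 3,4-epoxy-4,7,4'-tris(trimethylsilyloxy)-6,8-diprenylflavan, epoxide oxygen on the face opposite the 2-aryl group (2,3-trans) | CC(C)=CCc1cc2c(c(CC=C(C)C)c1O[Si](C)(C)C)O[C@H](c1ccc(O[Si](C)(C)C)cc1)[C@H]1O[C@@]21O[Si](C)(C)C | intermediate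
12 | Lespeflorin B2, (2R,3R)-3,7-dihydroxy-2-(4-hydroxyphenyl)-6,8-bis(3-methylbut-2-enyl)chroman-4-one | CC(C)=CCc1cc2c(c(CC=C(C)C)c1O)O[C@H](c1ccc(O)cc1)[C@@H](O)C2=O | target

**Totals**
Total step count: 4. Longest linear sequence: 4 (1 → 5 → 8 → 9 → 12).

**Steps most likely to fail, with fallbacks**

Step 3 (enantioselective ring closure of the unprotected, unactivated chalcone). The risks are a slow reaction and low ee, because the free 4- and 4'-OH groups are strong donors and compete for the basic site of the catalyst. The fallback sets out from 8 and comes back at 9. Chalcone 8 is acetylated at the two non-chelated phenols (Ac2O 2.2 equiv, pyridine, 0 °C; the hydrogen-bonded 2'-OH stays free) to give (E)-4,4'-di-O-acetyl-2'-hydroxy-3',5'-diprenylchalcone F2. The acetates turn both donors into weak acceptors, which makes the enone more electrophilic and the 2'-OH more acidic, and they remove the acidic spectator phenols. The same thiourea-catalysed oxa-Michael closure then gives (2S)-7,4'-diacetoxy-6,8-diprenylflavanone F3. Neutral deacetylation (NH4OAc, MeOH–H2O, rt) returns 9 without opening the ring.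

Step 1 (double C-prenylation). The risks are low yield and mixtures of mono-, di- and O-prenylated products. The fallback sets out from 1 and comes back at 5. Compound 1 is iodinated at its two activated positions (I2, HIO3, aq EtOH, 40 °C) to give 2,4-dihydroxy-3,5-diiodoacetophenone F1. Both C–I bonds are then coupled with tributyl(3-methylbut-2-enyl)stannane under Stille conditions (Pd(PPh3)4, DMF, 80 °C), where the η3-prenyl palladium intermediate eliminates at its unsubstituted terminus, to give 5. This replaces ambident phenoxide alkylation by a regiodefined cross-coupling.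

Step 4 (C3 hydroxylation). The risks are epoxidation of a prenyl group by DMDO and partial loss of C2 integrity during enolisation. The fallback sets out from 9 and comes back at 12. Flavanone 9 is silylated (TBSCl, imidazole, cat. DMAP, DMF, 40 °C) to give (2S)-7,4'-bis(tert-butyldimethylsilyloxy)-6,8-diprenylflavanone F4. Its potassium enolate (KHMDS, THF, –78 °C, 5 min) is hydroxylated with 2-(phenylsulfonyl)-3-phenyloxaziridine, an oxidant that does not touch isolated alkenes and attacks anti to the 2-aryl group, to give (2R,3R)-7,4'-bis(tert-butyldimethylsilyloxy)-3-hydroxy-6,8-diprenylflavanone F5. Buffered desilylation (TBAF/AcOH, THF, 0 °C) gives 12.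

**Further compounds**
F1 | step 1 | 2,4-dihydroxy-3,5-diiodoacetophenone | CC(=O)c1cc(I)c(O)c(I)c1O
F2 | step 3 | (E)-4,4'-di-O-acetyl-2'-hydroxy-3',5'-diprenylchalcone | CC(C)=CCc1cc(C(=O)/C=C/c2ccc(OC(C)=O)cc2)c(O)c(CC=C(C)C)c1OC(C)=O
F3 | step 3 | (2S)-7,4'-diacetoxy-6,8-diprenylflavanone | CC(C)=CCc1cc2c(c(CC=C(C)C)c1OC(C)=O)O[C@H](c1ccc(OC(C)=O)cc1)CC2=O
F4 | step 4 | (2S)-7,4'-bis(tert-butyldimethylsilyloxy)-6,8-diprenylflavanone | CC(C)=CCc1cc2c(c(CC=C(C)C)c1O[Si](C)(C)C(C)(C)C)O[C@H](c1ccc(O[Si](C)(C)C(C)(C)C)cc1)CC2=O
F5 | step 4 | (2R,3R)-7,4'-bis(tert-butyldimethylsilyloxy)-3-hydroxy-6,8-diprenylflavanone | CC(C)=CCc1cc2c(c(CC=C(C)C)c1O[Si](C)(C)C(C)(C)C)O[C@H](c1ccc(O[Si](C)(C)C(C)(C)C)cc1)[C@@H](O)C2=O
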